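**Plan**
- The retrosynthesis first cuts the depside ester bond between the ring A carbonyl and the oxygen on C4 of ring B, giving ring A acid 17 and ring B phenol 12.
- In each ring it then cuts the aryl–heptyl bond and the neighbouring aryl–carboxyl bond together.
- Ring B carries heptyl (C2), carboxyl (C1) and methoxy (C6) on three adjacent carbons. A 3-methoxybenzyne gives this pattern when a carbon nucleophile adds to the aryne carbon away from the methoxy group and an electrophile is taken up at the carbon beside it.
- Forward: fluoroarene 3 is converted by metalation, aryne formation, heptyl addition and carboxylation into ring B acid 9, which is benzylated and desilylated. Ring A acid 17 is made the same way from 1-fluoro-3,5-dimethoxybenzene.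
- The halves are joined by a mixed-anhydride esterification and the benzyl ester is removed by hydrogenolysis. No ring is formed and the target has no stereocentre.

Key step: step 2

Remark: heptylmagnesium bromide is taken as the commercial ethereal solution (otherwise it is made from 1-bromoheptane and magnesium). Ring B is the benzoic acid ring (carboxyl on C1) and ring A is the dimethoxybenzoyl ring.

**Route**

Step 1
Reactants: 1 3-fluoro-5-methoxyphenol; 2 triisopropylsilyl chloride
Product: 3 1-fluoro-3-methoxy-5-(triisopropylsilyloxy)benzene
Conditions: TIPSCl, imidazole, DMF, rt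
Reagents that add atoms: triisopropylsilyl chloride (2), CC(C)[Si](Cl)(C(C)C)C(C)C
Why: Imidazole-promoted silyl ether formation on a phenol is routine, and the bulky triisopropylsilyl group is chosen because it does not coordinate alkyllithiums and shields its two ortho protons.

Step 2
Reactants: 3 1-fluoro-3-methoxy-5-(triisopropylsilyloxy)benzene; 4 heptylmagnesium bromide; 5 carbon dioxide
Product: 9 2-heptyl-6-methoxy-4-(triisopropylsilyloxy)benzoic acid, via aryllithium 6 (not isolated), via methoxyaryne 7 (not isolated), via arylmagnesium bromide 8 (not isolated)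
Conditions: s-BuLi (1.05 equiv), THF, −78 °C; n-C7H15MgBr (2 equiv, Et2O), −78 °C → rt; CO2 (gas), −40 °C → rt; 1 M HCl, 0 °C
Reagents that add atoms: heptylmagnesium bromide (4), CCCCCCC[Mg]Br; carbon dioxide (5), O=C=O
Why: With the C–F carbon of 3 taken as C1, sec-butyllithium removes H-2, the proton flanked by fluorine and methoxy, and aryllithium 6 loses lithium fluoride on warming to give aryne 7. The Grignard reagent adds to the aryne carbon meta to the methoxy group, so the carbon–magnesium bond of 8 forms ortho to the inductively withdrawing, coordinating methoxy oxygen, and 8 is then carboxylated by carbon dioxide. The closest known reaction type is carbometalation of 3-alkoxyarynes generated from ortho-metalated 3-haloanisoles with electrophilic trapping of the new arylmetal (aryne vicinal difunctionalization). No ring is closed and no stereocentre is created. Site selectivity in the metalation should come from the cooperative acidification of H-2 by fluorine and methoxy and from the bulky, non-coordinating silyloxy group shielding H-4 and H-6; regioselectivity in the addition should come from polarisation of the aryne by the adjacent methoxy group. sec-Butyllithium is kept near one equivalent so that no alkyllithium competes with the Grignard reagent for the aryne.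

Step 3
Reactants: 9 2-heptyl-6-methoxy-4-(triisopropylsilyloxy)benzoic acid; 10 benzyl bromide
Product: 11 benzyl 2-heptyl-6-methoxy-4-(triisopropylsilyloxy)benzoate
Conditions: BnBr, KHCO3, DMF, rt
Reagents that add atoms: benzyl bromide (10), BrCc1ccccc1
Why: SN2 alkylation of the carboxylate takes place at the benzylic carbon, so the two ortho substituents that would block a Fischer esterification do not interfere, and bicarbonate is too weak a base to cleave the aryl silyl ether.

Step 4
Reactants: 11 benzyl 2-heptyl-6-methoxy-4-(triisopropylsilyloxy)benzoate
Product: 12 benzyl 2-heptyl-4-hydroxy-6-methoxybenzoate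
Conditions: TBAF, AcOH, THF, 0 °C
Reagents that add atoms: none
Why: Fluoride-induced desilylation of an aryl silyl ether is fast, and the acetic acid buffer keeps the liberated phenoxide from attacking the hindered benzyl ester.

Step 5
Reactants: 13 1-fluoro-3,5-dimethoxybenzene; 4 heptylmagnesium bromide; 5 carbon dioxide
Product: 17 2-heptyl-4,6-dimethoxybenzoic acid, via aryllithium 14 (not isolated), via dimethoxyaryne 15 (not isolated), via arylmagnesium bromide 16 (not isolated)
Conditions: s-BuLi (1.05 equiv), THF, −78 °C; n-C7H15MgBr (2 equiv, Et2O), −78 °C → rt; CO2 (gas), −40 °C → rt; 1 M HCl, 0 °C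
Reagents that add atoms: heptylmagnesium bromide (4), CCCCCCC[Mg]Br; carbon dioxide (5), O=C=O
Why: The aryne carbomagnesiation–carboxylation of step 2 applies to this symmetric fluoroarene, where a proton flanked by fluorine and methoxy should be removed in preference to the one between the two methoxy groups, and the Grignard reagent again adds away from the neighbouring methoxy so that the carboxyl ends up between heptyl and methoxy.

Step 6
Reactants: 17 2-heptyl-4,6-dimethoxybenzoic acid; 12 benzyl 2-heptyl-4-hydroxy-6-methoxybenzoate
Product: 19 benzyl 2-heptyl-4-[(2-heptyl-4,6-dimethoxybenzoyl)oxy]-6-methoxybenzoate, via mixed anhydride 18 (not isolated)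
Conditions: (CF3CO)2O, toluene, 0 °C → rt
Reagents that add atoms: none
Why: Trifluoroacetic anhydride turns the hindered, electron-rich acid into a mixed anhydride that ionises readily towards an acylium ion, which acylates the phenol oxygen (mixed-anhydride esterification, a standard route to depside esters), while the benzyl ester and methyl ethers are inert.

Step 7
Reactants: 19 benzyl 2-heptyl-4-[(2-heptyl-4,6-dimethoxybenzoyl)oxy]-6-methoxybenzoate
Product: 20 2-heptyl-4-[(2-heptyl-4,6-dimethoxybenzoyl)oxy]-6-methoxybenzoic acid
Conditions: H2 (1 atm), 10% Pd/C, EtOAc, rt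
Reagents that add atoms: none
Why: Catalytic hydrogenolysis cleaves the benzylic C–O bond of the benzyl ester under neutral conditions that leave the aryl ester link, the methyl ethers and both arene rings untouched.

**Compound list**

1 | 3-fluoro-5-methoxyphenol | COc1cc(O)cc(F)c1 | starting material
2 | triisopropylsilyl chloride | CC(C)[Si](Cl)(C(C)C)C(C)C | starting material
3 | 1-fluoro-3-methoxy-5-(triisopropylsilyloxy)benzene | COc1cc(O[Si](C(C)C)(C(C)C)C(C)C)cc(F)c1 | intermediate
4 | heptylmagnesium bromide | CCCCCCC[Mg]Br | starting material
5 | carbon dioxide | O=C=O | starting material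
6 | [2-fluoro-6-methoxy-4-(triisopropylsilyloxy)phenyl]lithium | COc1cc(O[Si](C(C)C)(C(C)C)C(C)C)cc(F)c1[Li] | intermediate
7 | 3-methoxy-5-(triisopropylsilyloxy)benzyne | COC1=CC(O[Si](C(C)C)(C(C)C)C(C)C)=CC#C1 | intermediate
8 | [2-heptyl-6-methoxy-4-(triisopropylsilyloxy)phenyl]magnesium bromide | CCCCCCCc1cc(O[Si](C(C)C)(C(C)C)C(C)C)cc(OC)c1[Mg]Br | intermediate
9 | 2-heptyl-6-methoxy-4-(triisopropylsilyloxy)benzoic acid | CCCCCCCc1cc(O[Si](C(C)C)(C(C)C)C(C)C)cc(OC)c1C(=O)O | intermediate
10 | benzyl bromide | BrCc1ccccc1 | starting material
11 | benzyl 2-heptyl-6-methoxy-4-(triisopropylsilyloxy)benzoate | CCCCCCCc1cc(O[Si](C(C)C)(C(C)C)C(C)C)cc(OC)c1C(=O)OCc1ccccc1 | intermediate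
12 | benzyl 2-heptyl-4-hydroxy-6-methoxybenzoate | CCCCCCCc1cc(O)cc(OC)c1C(=O)OCc1ccccc1 | intermediate
13 | 1-fluoro-3,5-dimethoxybenzene | COc1cc(OC)cc(F)c1 | starting material
14 | (2-fluoro-4,6-dimethoxyphenyl)lithium | COc1cc(OC)c([Li])c(F)c1 | intermediate
15 | 3,5-dimethoxybenzyne | COC1=CC(OC)=CC#C1 | intermediate
16 | (2-heptyl-4,6-dimethoxyphenyl)magnesium bromide | CCCCCCCc1cc(OC)cc(OC)c1[Mg]Br | intermediate
17 | 2-heptyl-4,6-dimethoxybenzoic acid | CCCCCCCc1cc(OC)cc(OC)c1C(=O)O | intermediate
18 | 2-heptyl-4,6-dimethoxybenzoic trifluoroacetic anhydride | CCCCCCCc1cc(OC)cc(OC)c1C(=O)OC(=O)C(F)(F)F | intermediate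
19 | benzyl 2-heptyl-4-[(2-heptyl-4,6-dimethoxybenzoyl)oxy]-6-methoxybenzoate | CCCCCCCc1cc(OC(=O)c2c(CCCCCCC)cc(OC)cc2OC)cc(OC)c1C(=O)OCc1ccccc1 | intermediate
20 | 2-heptyl-4-[(2-heptyl-4,6-dimethoxybenzoyl)oxy]-6-methoxybenzoic acid (CNP0300299.0) | CCCCCCCc1cc(OC(=O)c2c(CCCCCCC)cc(OC)cc2OC)cc(OC)c1C(=O)O | target

**Step count**

Total steps: 7. Longest linear sequence: 6 steps (steps 1, 2, 3, 4, 6 and 7, from compound 1).

**Steps most likely to fail**

1. Step 2. The risks are that sec-butyl residues compete with the Grignard reagent for the aryne, that fluoride loss is incomplete once lithium and magnesium species are mixed, or that the arylmagnesium is protonated before it meets carbon dioxide. The fallback makes the two ring bonds in the reverse order and avoids the aryne. It sets out from 3: metalation as before, but the cold aryllithium 6 is carboxylated at −78 °C before any fluoride is lost, which should give 2-fluoro-6-methoxy-4-(triisopropylsilyloxy)benzoic acid F1. F1 is then treated with heptylmagnesium bromide 4 in THF (−78 °C → rt). The first equivalent forms the bromomagnesium carboxylate of F1 and a second is delivered to the ortho C–F carbon, where fluoride is displaced by addition–elimination (carboxylate-assisted nucleophilic aromatic substitution of a 2-fluorobenzoic acid; fluoride is a better leaving group than the other ortho substituent, methoxy). Acidic work-up returns the route at 9.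

2. Step 6. The risks are that trifluoroacetylation of the phenol outruns aroylation, that the acylium ion acylates an electron-rich ring carbon, or that the benzyl ester is eroded in the acidic medium. The fallback moves to a preformed acyl chloride under basic conditions. It sets out from 17, which with oxalyl chloride and catalytic DMF in CH2Cl2 should give 2-heptyl-4,6-dimethoxybenzoyl chloride F2. After removal of volatiles, F2 acylates phenol 12 in CH2Cl2 with Et3N and catalytic DMAP (nucleophilic-catalysis acylation), coming back at 19.

3. Step 5. The risks are metalation between the two methoxy groups, which gives an aryllithium that cannot eliminate, and the same competition and capture problems as in step 2. The fallback builds ring A without an aryne and sets out from Grignard reagent 4. A Kumada coupling of 4 with commercial 1-bromo-3,5-dimethoxybenzene (NiCl2(dppp), THF) should give 1-heptyl-3,5-dimethoxybenzene F3. Vilsmeier–Haack formylation (POCl3, DMF, then aqueous hydrolysis) should go ortho to the heptyl chain and para to a methoxy group, giving 2-heptyl-4,6-dimethoxybenzaldehyde F4. Pinnick oxidation (NaClO2, NaH2PO4, 2-methyl-2-butene, t-BuOH/H2O) returns the route at 17.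

**Further compounds**

F1 | step 2 | 2-fluoro-6-methoxy-4-(triisopropylsilyloxy)benzoic acid | COc1cc(O[Si](C(C)C)(C(C)C)C(C)C)cc(F)c1C(=O)O
F2 | step 6 | 2-heptyl-4,6-dimethoxybenzoyl chloride | CCCCCCCc1cc(OC)cc(OC)c1C(=O)Cl
F3 | step 5 | 1-heptyl-3,5-dimethoxybenzene | CCCCCCCc1cc(OC)cc(OC)c1
F4 | step 5 | 2-heptyl-4,6-dimethoxybenzaldehyde | CCCCCCCc1cc(OC)cc(OC)c1C=O
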